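**Retrosynthetic overview**
- Feature: each bridging CH2 joins C5 of a ring B (the CH between the C4 and C6 hydroxyls) to a ring C carbon that is ortho to one ring C hydroxyl and para to the other. The central orcinol ring C can therefore act twice as a quinone methide, and ring B is the carbon nucleophile.
- Both CH2–C(B5) bonds are cut, giving ring C diol 16 and two molecules of the A–O–B diaryl ether acid 12. The CO2H of 12 at B3 blocks the other activated ring B carbon and is removed last as CO2.
- 12 comes from SNAr of ring B phenol 10 on ring A fluoride 5, then global hydrogenolysis. 10 is made from orsellinic acid (bromination, borylation/oxidation). 5 is made from 3-fluoro-5-methylphenol (para-bromination, ortho-metalation/formylation between F and O, carbonylation).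
- 16 comes from 3,5-dimethoxytoluene by double Rieche formylation, demethylation and borohydride reduction.
- No ring is formed in the route; all five benzene rings come intact from the starting materials.

Key step: step 13

Remark: the target has no stereocentre and is achiral, so no stereocontrol is needed. Ring B locants used here: B1 carries the ether oxygen to ring A, B2 the methyl, B3 the blocking carboxyl, B4 and B6 the hydroxyls, B5 the CH between them.

**Route**

Step 1
Reactants: 1 3-fluoro-5-methylphenol
Product: 2 4-bromo-3-fluoro-5-methylphenol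
Conditions: NBS (1.0 equiv), MeCN, −20 → 0 °C
Reagents that add atoms: N-bromosuccinimide, O=C1CCC(=O)N1Br
Why: Electrophilic aromatic bromination of a phenol goes para to the hydroxyl, here the carbon between F and CH3, as in the para-bromination of 3,5-dimethylphenol.

Step 2
Reactants: 2 4-bromo-3-fluoro-5-methylphenol
Product: 3 5-(benzyloxy)-2-bromo-1-fluoro-3-methylbenzene
Conditions: BnBr, K2CO3, DMF, rt
Reagents that add atoms: benzyl bromide, BrCc1ccccc1
Why: Williamson etherification of the phenoxide; benzyl is chosen so that all O-protecting groups of the later diaryl ether fall in one hydrogenolysis.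

Step 3
Reactants: 3 5-(benzyloxy)-2-bromo-1-fluoro-3-methylbenzene
Product: 4 6-(benzyloxy)-3-bromo-2-fluoro-4-methylbenzaldehyde
Conditions: LDA, THF, −78 °C; DMF; then 1 M HCl
Reagents that add atoms: N,N-dimethylformamide, CN(C)C=O
Why: Directed ortho-metalation removes the ring hydrogen flanked by fluorine and the alkoxy group, the most acidic one; LDA does not exchange the bromine, the aryllithium is stable to LiF loss at −78 °C, and DMF formylates it.

Step 4
Reactants: 4 6-(benzyloxy)-3-bromo-2-fluoro-4-methylbenzaldehyde
Product: 5 methyl 4-(benzyloxy)-2-fluoro-3-formyl-6-methylbenzoate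
Conditions: CO (1 atm), MeOH, Pd(OAc)2 (cat.), Xantphos (cat.), Et3N, toluene, 80 °C
Reagents that add atoms: carbon monoxide, [C-]#[O+]; methanol, CO
Why: Palladium-catalysed methoxycarbonylation of the aryl bromide; the aldehyde, aryl fluoride and benzyl ether are inert to Pd(0)/CO, and the wide-bite-angle ligand tolerates the two ortho substituents.

Step 5
Reactants: 6 orsellinic acid (2,4-dihydroxy-6-methylbenzoic acid)
Product: 7 benzyl 2,4-bis(benzyloxy)-6-methylbenzoate
Conditions: BnBr (3.5 equiv), K2CO3, DMF, 70 °C
Reagents that add atoms: benzyl bromide, BrCc1ccccc1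
Why: Exhaustive O-alkylation (carboxylate first, then the 4-OH, then the chelated 2-OH on warming) gives the benzyl ester and both benzyl ethers in one operation.

Step 6
Reactants: 7 benzyl 2,4-bis(benzyloxy)-6-methylbenzoate
Product: 8 benzyl 4,6-bis(benzyloxy)-3-bromo-2-methylbenzoate
Conditions: NBS, MeCN, 0 °C → rt
Reagents that add atoms: N-bromosuccinimide, O=C1CCC(=O)N1Br
Why: Electrophilic bromination of a 1,3-dialkoxyarene takes the carbon para to one alkoxy group and next to the methyl, not the shielded carbon between the two alkoxy groups, as in the dibromination of 3,5-dimethoxytoluene.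

Step 7
Reactants: 8 benzyl 4,6-bis(benzyloxy)-3-bromo-2-methylbenzoate
Product: 10 benzyl 4,6-bis(benzyloxy)-3-hydroxy-2-methylbenzoate, via aryl pinacol boronate 9 (not isolated)
Conditions: B2pin2, Pd(OAc)2/SPhos (cat.), KOAc, dioxane, 90 °C; then H2O2, aq. NaOH, THF, 0 °C
Reagents that add atoms: bis(pinacolato)diboron, CC1(C)OB(OC1(C)C)B1OC(C)(C)C(C)(C)O1; hydrogen peroxide, OO
Why: Miyaura borylation of the hindered aryl bromide with a biaryl phosphine catalyst, then oxidation of the C–B bond by 1,2-aryl shift to peroxide oxygen, gives the phenol; the di-ortho-substituted benzyl ester survives the brief cold base.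

Step 8
Reactants: 5 methyl 4-(benzyloxy)-2-fluoro-3-formyl-6-methylbenzoate; 10 benzyl 4,6-bis(benzyloxy)-3-hydroxy-2-methylbenzoate
Product: 11 benzyl 4,6-bis(benzyloxy)-3-[3-(benzyloxy)-2-formyl-6-(methoxycarbonyl)-5-methylphenoxy]-2-methylbenzoate
Conditions: K2CO3, DMF, 70 °C
Reagents that add atoms: none
Why: SNAr: the fluorine lies between an ortho formyl and an ortho methoxycarbonyl group, which stabilise the Meisenheimer intermediate, the benzyloxy group is meta to it, and the only free hydroxyl of 10 is the nucleophile.

Step 9
Reactants: 11 the perbenzylated diaryl ether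
Product: 12 3-[2-formyl-3-hydroxy-6-(methoxycarbonyl)-5-methylphenoxy]-4,6-dihydroxy-2-methylbenzoic acid
Conditions: H2 (1 atm), 10% Pd/C, EtOAc/THF, rt
Reagents that add atoms: none
Why: Hydrogenolysis removes three benzyl ethers and the benzyl ester; the 2,6-dioxygenated aryl aldehyde is a poor substrate for Pd/C at 1 atm, and the reaction is stopped after uptake of four equivalents of hydrogen.

Step 10
Reactants: 13 3,5-dimethoxytoluene
Product: 14 4,6-dimethoxy-2-methylbenzene-1,3-dicarbaldehyde
Conditions: Cl2CHOMe (4 equiv), TiCl4 (4 equiv), CH2Cl2, 0 °C → rt; then ice/aq. HCl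
Reagents that add atoms: dichloromethyl methyl ether, COC(Cl)Cl; water, O
Why: Rieche formylation: the first formyl enters next to the methyl and para to a methoxy group, and the second takes the equivalent carbon on the other side of the methyl, the carbon between the two methoxy groups being the least accessible.

Step 11
Reactants: 14 4,6-dimethoxy-2-methylbenzene-1,3-dicarbaldehyde
Product: 15 4,6-dihydroxy-2-methylbenzene-1,3-dicarbaldehyde
Conditions: BBr3, CH2Cl2, −78 °C → rt; then H2O
Reagents that add atoms: none
Why: Lewis-acid cleavage of aryl methyl ethers; each methoxy group is ortho to a formyl group, which assists demethylation by chelation, and the aldehydes are restored on aqueous work-up.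

Step 12
Reactants: 15 4,6-dihydroxy-2-methylbenzene-1,3-dicarbaldehyde
Product: 16 4,6-bis(hydroxymethyl)-5-methylbenzene-1,3-diol
Conditions: NaBH4, THF/EtOH, 0 °C; pH 7 phosphate buffer; crude diol used at once
Reagents that add atoms: none
Why: Borohydride reduction of both aryl aldehydes; low temperature, short reaction time and neutral work-up limit hydride reduction of a derived quinone methide to a methyl group.

Step 13
Reactants: 12 the diaryl ether acid (5 equiv); 16 4,6-bis(hydroxymethyl)-5-methylbenzene-1,3-diol
Product: 20 the bis-acid (target carrying a CO2H at B3 of each ring B), via ring C ortho-quinone methide 17 (not isolated), via mono-benzylated acid 18 (not isolated), via second ortho-quinone methide 19 (not isolated)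
Conditions: 16 in dioxane added over 8 h (syringe pump) to 12, NaOAc/AcOH buffer (pH 5), dioxane/H2O, 50 °C, Ar
Reagents that add atoms: none
Why: In the mildly acidic buffer each CH2OH of 16, which is ortho to one ring C hydroxyl and para to the other, should lose water to give a quinone methide (17, then 19), and B5 of 12 adds to the exocyclic methylene, after which both rings rearomatise by tautomerisation. The closest known reaction is the Friedel–Crafts-type benzylation of resorcinols and acylphloroglucinols by ortho-hydroxybenzyl alcohols through quinone methides, as in novolac formation. No ring is closed and no stereocentre is formed. Site selectivity on ring B is secured by the carboxyl at B3, which occupies the only other activated carbon, while ring A is deactivated by its ester and aldehyde. Cross-coupling must outrun self-condensation of ring C through its free carbon between the two hydroxyls, and this is secured kinetically by adding 16 slowly to a large excess of 12. O-Alkylation by the quinone methide is reversible under these conditions and should drain into the C-benzylated product.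

Step 14
Reactants: 20 the bis-acid
Product: 21 praesorether G
Conditions: DMSO/H2O (9:1), 110 °C, Ar
Reagents that add atoms: none
Why: Thermal protodecarboxylation of 2,4-dihydroxybenzoic acids (ipso-protonation ortho and para to the hydroxyls, then loss of CO2), helped by the flanking methyl and benzyl groups; the ring A methyl ester and aldehyde are stable under these neutral conditions.

**Compound list**
1 | 3-fluoro-5-methylphenol | Cc1cc(O)cc(F)c1 | starting material
2 | 4-bromo-3-fluoro-5-methylphenol | Cc1cc(O)cc(F)c1Br | intermediate
3 | 5-(benzyloxy)-2-bromo-1-fluoro-3-methylbenzene | Cc1cc(OCc2ccccc2)cc(F)c1Br | intermediate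
4 | 6-(benzyloxy)-3-bromo-2-fluoro-4-methylbenzaldehyde | O=Cc1c(F)c(Br)c(C)cc1OCc1ccccc1 | intermediate
5 | methyl 4-(benzyloxy)-2-fluoro-3-formyl-6-methylbenzoate | COC(=O)c1c(C)cc(OCc2ccccc2)c(C=O)c1F | intermediate
6 | orsellinic acid (2,4-dihydroxy-6-methylbenzoic acid) | Cc1cc(O)cc(O)c1C(=O)O | starting material
7 | benzyl 2,4-bis(benzyloxy)-6-methylbenzoate | Cc1cc(OCc2ccccc2)cc(OCc2ccccc2)c1C(=O)OCc1ccccc1 | intermediate
8 | benzyl 4,6-bis(benzyloxy)-3-bromo-2-methylbenzoate | Cc1c(Br)c(OCc2ccccc2)cc(OCc2ccccc2)c1C(=O)OCc1ccccc1 | intermediate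
9 | benzyl 4,6-bis(benzyloxy)-2-methyl-3-(4,4,5,5-tetramethyl-1,3,2-dioxaborolan-2-yl)benzoate | Cc1c(B2OC(C)(C)C(C)(C)O2)c(OCc2ccccc2)cc(OCc2ccccc2)c1C(=O)OCc1ccccc1 | intermediate
10 | benzyl 4,6-bis(benzyloxy)-3-hydroxy-2-methylbenzoate | Cc1c(O)c(OCc2ccccc2)cc(OCc2ccccc2)c1C(=O)OCc1ccccc1 | intermediate
11 | benzyl 4,6-bis(benzyloxy)-3-[3-(benzyloxy)-2-formyl-6-(methoxycarbonyl)-5-methylphenoxy]-2-methylbenzoate | COC(=O)c1c(C)cc(OCc2ccccc2)c(C=O)c1Oc1c(C)c(C(=O)OCc2ccccc2)c(OCc2ccccc2)cc1OCc1ccccc1 | intermediate
12 | 3-[2-formyl-3-hydroxy-6-(methoxycarbonyl)-5-methylphenoxy]-4,6-dihydroxy-2-methylbenzoic acid | COC(=O)c1c(C)cc(O)c(C=O)c1Oc1c(C)c(C(=O)O)c(O)cc1O | intermediate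
13 | 3,5-dimethoxytoluene | COc1cc(C)cc(OC)c1 | starting material
14 | 4,6-dimethoxy-2-methylbenzene-1,3-dicarbaldehyde | Cc1c(C=O)c(OC)cc(OC)c1C=O | intermediate
15 | 4,6-dihydroxy-2-methylbenzene-1,3-dicarbaldehyde | Cc1c(C=O)c(O)cc(O)c1C=O | intermediate
16 | 4,6-bis(hydroxymethyl)-5-methylbenzene-1,3-diol | Cc1c(CO)c(O)cc(O)c1CO | intermediate
17 | ring C ortho-quinone methide (3-hydroxy-4-(hydroxymethyl)-5-methyl-6-methylidenecyclohexa-2,4-dien-1-one) | C=C1C(=O)C=C(O)C(CO)=C1C | intermediate
18 | mono-benzylated acid (12 carrying the 2,4-dihydroxy-5-(hydroxymethyl)-6-methylbenzyl group at B5) | COC(=O)c1c(C)cc(O)c(C=O)c1Oc1c(C)c(C(=O)O)c(O)c(Cc2c(O)cc(O)c(CO)c2C)c1O | intermediate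
19 | second ortho-quinone methide (18 after loss of water from the remaining CH2OH) | COC(=O)c1c(C)cc(O)c(C=O)c1Oc1c(C)c(C(=O)O)c(O)c(CC2=C(C)C(=C)C(=O)C=C2O)c1O | intermediate
20 | bis-acid: praesorether G carrying a CO2H at B3 of each ring B | COC(=O)c1c(C)cc(O)c(C=O)c1Oc1c(C)c(C(=O)O)c(O)c(Cc2c(O)cc(O)c(Cc3c(O)c(C(=O)O)c(C)c(Oc4c(C=O)c(O)cc(C)c4C(=O)OC)c3O)c2C)c1O | intermediate
21 | praesorether G | COC(=O)c1c(C)cc(O)c(C=O)c1Oc1c(C)cc(O)c(Cc2c(O)cc(O)c(Cc3c(O)cc(C)c(Oc4c(C=O)c(O)cc(C)c4C(=O)OC)c3O)c2C)c1O | target

**Step count**
Total: 14 steps. Longest linear sequence: 8 steps (1, 2, 3, 4, 8, 9, 13, 14).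

**Steps most likely to fail**

Step 13. The quinone methides may be captured by the free carbon of another ring C, or of the product's ring C, faster than by B5 of 12, leading to oligomers. Attack at the carboxyl-bearing B3 with loss of CO2 is a lesser risk. Fallback, from 16 back to 20: peracetylation (Ac2O, pyridine, 0 °C) should give the storable tetraacetate [4,6-bis(acetyloxy)-2-methyl-1,3-phenylene]bis(methylene) diacetate F1, in which ring C is no longer nucleophilic. F1 is then treated with excess 12 and K2CO3 in MeOH/THF at 0 °C → rt. Cleavage of each phenolic acetate releases a phenoxide that expels the benzylic acetate, so the quinone methides form one at a time under base in the presence of the polyanion of 12, and the route is rejoined at 20.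

Step 12. The electron-rich bis-benzylic diol may be over-reduced to methyl groups through a quinone methide, or may self-condense during work-up and concentration. Fallback, from 15 back to 20: double reductive amination with morpholine and NaBH(OAc)3 (1,2-dichloroethane, rt) should give the stable Mannich base 4,6-bis(morpholin-4-ylmethyl)-5-methylbenzene-1,3-diol F2. Heating F2 with excess 12 in dioxane at 70–80 °C, where the acid protonates the amine, should expel morpholine and generate the same quinone methides for capture at B5, rejoining at 20.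

Step 7. Oxidative addition at the di-ortho-substituted, electron-rich C–Br bond may stall and protodebromination may take over; a wrong bromination site in step 6 would also surface here. Fallback, from 6 back to 10: selective carboxylate alkylation (BnBr, KHCO3, DMF) should give benzyl 2,4-dihydroxy-6-methylbenzoate F3. Elbs persulfate oxidation (K2S2O8, aq. NaOH/pyridine, rt) places oxygen para to the 2-hydroxyl and gives the potassium aryl sulfate, benzyl 2,4-dihydroxy-6-methyl-5-(sulfonatooxy)benzoate potassium salt F4. Benzylation of its two free hydroxyls (BnBr, K2CO3, DMF) gives benzyl 2,4-bis(benzyloxy)-6-methyl-5-(sulfonatooxy)benzoate potassium salt F5, and acid hydrolysis of the sulfate (aq. HCl, dioxane, 60 °C) frees the phenol 10.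

**Further compounds**
F1 | step 13 | [4,6-bis(acetyloxy)-2-methyl-1,3-phenylene]bis(methylene) diacetate | CC(=O)OCc1c(C)c(COC(C)=O)c(OC(C)=O)cc1OC(C)=O
F2 | step 12 | 4,6-bis(morpholin-4-ylmethyl)-5-methylbenzene-1,3-diol | Cc1c(CN2CCOCC2)c(O)cc(O)c1CN1CCOCC1
F3 | step 7 | benzyl 2,4-dihydroxy-6-methylbenzoate | Cc1cc(O)cc(O)c1C(=O)OCc1ccccc1
F4 | step 7 | benzyl 2,4-dihydroxy-6-methyl-5-(sulfonatooxy)benzoate potassium salt | Cc1c(OS(=O)(=O)[O-])c(O)cc(O)c1C(=O)OCc1ccccc1.[K+]
F5 | step 7 | benzyl 2,4-bis(benzyloxy)-6-methyl-5-(sulfonatooxy)benzoate potassium salt | Cc1c(OS(=O)(=O)[O-])c(OCc2ccccc2)cc(OCc2ccccc2)c1C(=O)OCc1ccccc1.[K+]
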